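**Retrosynthetic overview**
1. Target ⇐ tetraol 25: one MnO2 operation makes the C15 enal and closes the trans-fused α-methylene γ-lactone (C12 onto 8-OH) last.
2. (1R)-Epoxide ⇐ C10 vinyl by 9-OH-directed, ligand-controlled vanadium epoxidation; vinyl ⇐ C1H2OH (Tamao oxidation, Wittig); C6 ester ⇐ axial alcohol ⇐ C6 ketone.
3. Key step: the C10 quaternary centre (C10–C1) and the C5–C4 bond are made together by a nickel-catalysed silicon-tethered radical cyclisation/alkenylation of a γ-silyloxy enone.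
4. Enone ⇐ quinone monoketal of 4-methoxy-2-methylphenol: asymmetric Rh conjugate alkenylation (C7), Rubottom oxidation (C8), reduction then inversion (C9), ketal hydrolysis (C6=O).
5. Ring order: carbocycle (from the arene) → temporary oxasilolane (step 12, opened in step 15) → oxirane (step 18) → γ-lactone (step 20).

Convention (assumption): elemane numbering of the target is used for all ring compounds (ring C5–C10; C14 methyl and C1–C2 on C10; C4(=C3)–C15 on C5; C11(=C13)–C12 on C7); β = face of the C14 methyl, so the target is 5β-side chain, 6β-O, 7β-side chain, 8α-O, 9α-OH, C1 α, 1R.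

**Step 1**
Reactants: 1 2-bromoprop-2-en-1-ol
Product: 2 tert-butyl[(2-bromoprop-2-en-1-yl)oxy]dimethylsilane
Conditions: TBSCl, imidazole, CH2Cl2, 0 °C to rt
Reagents that add atoms: tert-butyldimethylsilyl chloride, CC(C)(C)[Si](C)(C)Cl
Why: Standard silyl ether protection of a primary allylic alcohol; no stereocentre.

**Step 2**
Reactants: 2 tert-butyl[(2-bromoprop-2-en-1-yl)oxy]dimethylsilane
Product: 3 tert-butyldimethyl{[2-(4,4,5,5-tetramethyl-1,3,2-dioxaborolan-2-yl)prop-2-en-1-yl]oxy}silane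
Conditions: B2pin2, PdCl2(PPh3)2 (3 mol %), PPh3 (6 mol %), KOPh, toluene, 50 °C
Reagents that add atoms: bis(pinacolato)diboron, CC1(C)OB(OC1(C)C)B1OC(C)(C)C(C)(C)O1
Why: Miyaura borylation of a 1-alkenyl bromide with phenoxide as base keeps the 1,1-disubstituted alkene intact; no stereocentre.

**Step 3**
Reactants: 4 4-methoxy-2-methylphenol
Product: 5 4,4-dimethoxy-2-methylcyclohexa-2,5-dien-1-one
Conditions: PhI(OAc)2, MeOH, 0 °C
Reagents that add atoms: methanol, CO
Why: Hypervalent-iodine oxidative dearomatisation of a para-methoxyphenol gives the quinone monoketal, which already carries the C9 and C6 oxygens and the C14 methyl; achiral.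

**Step 4**
Reactants: 5 4,4-dimethoxy-2-methylcyclohexa-2,5-dien-1-one; 3 alkenyl pinacol boronate
Product: 6 (5S)-5-[3-(tert-butyldimethylsilyloxy)prop-1-en-2-yl]-4,4-dimethoxy-2-methylcyclohex-2-en-1-one (C7 side chain β)
Conditions: [Rh(OH)(cod)]2 (2.5 mol %), (S)-BINAP (6 mol %), KOH (0.2 equiv), 1,4-dioxane/H2O 10:1, 40 °C
Reagents that add atoms: none
Why: Hayashi–Miyaura rhodium-catalysed asymmetric 1,4-addition; the alkenylrhodium adds only to the α-unsubstituted enone C7=C8 (the α-methyl enone is much slower), and (S)-BINAP, in the sense known for 3-substituted cyclohexanones, sets C7 (5S).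

**Step 5**
Reactants: 6 conjugate adduct
Product: 8 C9 trimethylsilyl dienol ether of 6 (C8=C9(OSiMe3)–C10=C5 diene), via lithium dienolate 7 (not isolated)
Conditions: LiN(i-Pr)2, THF, −78 °C; then Me3SiCl, −78 to 0 °C
Reagents that add atoms: chlorotrimethylsilane, C[Si](C)(C)Cl
Why: Kinetic enolate formation and O-silylation; C8 is the only enolisable position because C6 is a ketal, and C7 is untouched.

**Step 6**
Reactants: 8 trimethylsilyl dienol ether
Product: 10 (5R,6R)-5-[3-(tert-butyldimethylsilyloxy)prop-1-en-2-yl]-6-hydroxy-4,4-dimethoxy-2-methylcyclohex-2-en-1-one (8α-OH), via 8α-trimethylsilyloxy ketone 9 (not isolated)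
Conditions: mCPBA, CH2Cl2, −20 °C; then citric acid (cat.), MeOH, 0 °C
Reagents that add atoms: meta-chloroperoxybenzoic acid, OOC(=O)c1cccc(Cl)c1
Why: Rubottom oxidation; the peracid attacks the electron-rich silyl enol ether on the face anti to the adjacent C7 side chain, and silyl migration then methanolysis gives the 8α-hydroxy ketone (trans to the C7 group).

**Step 7**
Reactants: 10 8α-hydroxy ketone
Product: 11 (5R,6R)-6-(tert-butyldimethylsilyloxy)-5-[3-(tert-butyldimethylsilyloxy)prop-1-en-2-yl]-4,4-dimethoxy-2-methylcyclohex-2-en-1-one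
Conditions: TBSCl, imidazole, DMF, rt
Reagents that add atoms: tert-butyldimethylsilyl chloride, CC(C)(C)[Si](C)(C)Cl
Why: Silyl ether protection of the α-ketol under non-Lewis-acidic conditions that leave the ketal alone; no stereocentre changes.

**Step 8**
Reactants: 11 bis-silyl enone
Product: 12 9β-allylic alcohol (8α-OTBS, 9β-OH trans to it, 6,6-dimethoxy, C5=C10, 7β side chain)
Conditions: NaBH4, CeCl3·7H2O, MeOH, −78 °C
Reagents that add atoms: none
Why: Luche 1,2-reduction; axial hydride delivery to the half-chair with pseudo-equatorial C7 and C8 groups gives the pseudo-equatorial 9β-alcohol, the wrong C9 epimer on purpose, inverted in step 9.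

**Step 9**
Reactants: 12 9β-allylic alcohol
Product: 14 9α-allylic alcohol (cis-8α,9α-diol, 8-O-TBS ether), via 9α-(4-nitrobenzoate) 13 (not isolated)
Conditions: PPh3, DIAD, 4-nitrobenzoic acid, THF, 0 °C to rt; then K2CO3 (cat.), MeOH, 0 °C
Reagents that add atoms: 4-nitrobenzoic acid, OC(=O)c1ccc(cc1)[N+](=O)[O-]
Why: Mitsunobu inversion (SN2 at the allylic carbinol; SN2′ is blocked by the ketal-flanked C5) and methanolysis of the activated ester give the 9α-alcohol, i.e. the cis-8α,9α-dioxygen pattern of the target.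

**Step 10**
Reactants: 14 9α-allylic alcohol
Product: 15 γ-hydroxy enone: 4-hydroxy-3-methyl-5-(tert-butyldimethylsilyloxy)-6-[3-(tert-butyldimethylsilyloxy)prop-1-en-2-yl]cyclohex-2-en-1-one, 4-OH cis to 5-OTBS, 6-side chain trans to 5-OTBS (C6=O, C5=C10, 9α-OH, 8α-OTBS, 7β)
Conditions: PPTS (cat.), acetone/H2O 10:1, rt
Reagents that add atoms: water, O
Why: Mild acid hydrolysis of the allylic dimethyl ketal unveils the C6 ketone as the transposed enone without touching the silyl ethers; no stereocentre changes.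

**Step 11**
Reactants: 15 γ-hydroxy enone
Product: 16 9α-O-[(bromomethyl)dimethylsilyl] ether of 15
Conditions: BrCH2SiMe2Cl, Et3N, DMAP (cat.), CH2Cl2, 0 °C
Reagents that add atoms: (bromomethyl)chlorodimethylsilane, BrC[Si](C)(C)Cl
Why: Silylation of the only free hydroxyl installs the temporary silicon tether on the α face, next to C10.

**Step 12**
Reactants: 16 bromomethylsilyl ether; 2 tert-butyl[(2-bromoprop-2-en-1-yl)oxy]dimethylsilane
Product: 17 cis-fused oxasilolane ketone: 6-oxo, 5β- and 7β-[3-(tert-butyldimethylsilyloxy)prop-1-en-2-yl], 8α-OTBS, 10β-methyl, C1H2 (α on C10) bridged through SiMe2 to the 9α-oxygen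
Conditions: NiBr2(dme) (10 mol %), 4,4′-di-tert-butyl-2,2′-bipyridine (12 mol %), Zn dust (3 equiv), NaI (0.3 equiv), DMA, 25 °C, slow addition of 16 to 2 (2 equiv)
Reagents that add atoms: none
Why: Proposed new method: nickel-catalysed silicon-tethered radical cyclisation/alkenylation of an enone, in which 2 adds oxidatively to zerovalent nickel, monovalent nickel abstracts bromine from Si–CH2Br, the α-silyl radical adds 5-exo to the enone β-carbon C10 from the α face dictated by the 9α-O–Si tether (C1 α, C14 β, quaternary centre set), and the C5 α-keto radical is captured by the alkenylnickel species (divalent to trivalent) and reductively eliminated to form C5–C4 on the β face, trans to the new C10–C1 bond and equatorial (also the thermodynamic epimer of this enolisable centre); the closest known reaction types are the tin-hydride cyclisation of bromomethylsilyl ethers of allylic alcohols and nickel-catalysed reductive radical cyclisation/cross-electrophile coupling of alkenes.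

**Step 13**
Reactants: 17 oxasilolane ketone
Product: 18 6β-alcohol of 17 (axial OH, cis to both side chains)
Conditions: LiBH(s-Bu)3, THF, −78 to −20 °C; H2O quench
Reagents that add atoms: none
Why: Bulky hydride reduction; the axial β C14 methyl blocks the axial β-face trajectory, so hydride enters equatorially from the α face and gives the axial 6β-alcohol.

**Step 14**
Reactants: 18 6β-alcohol; 19 (S)-2-methylbutanoic anhydride
Product: 20 6β-O-[(2S)-2-methylbutanoyl] ester of 18
Conditions: DMAP (1 equiv), Et3N, CH2Cl2, 35 °C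
Reagents that add atoms: none
Why: DMAP-catalysed acyl transfer to the only free hydroxyl (9-O and C1 are tied up in the oxasilolane); the anhydride avoids ketene formation, so the (S) α-centre is kept.

**Step 15**
Reactants: 20 ester
Product: 21 diol: C10 α-hydroxymethyl (C1) and 9α-OH, 6β-ester, 8α-OTBS, both side chains as TBS ethers
Conditions: 30 % H2O2, KF, KHCO3, THF/MeOH 1:1, 40 °C
Reagents that add atoms: hydrogen peroxide, OO
Why: Tamao–Fleming oxidation of the cyclic alkoxysilane turns C1–Si into C1–OH and frees 9α-OH; the hindered ester, the silyl ethers and the unactivated alkenes survive.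

**Step 16**
Reactants: 21 diol
Product: 22 C1 aldehyde (C10 α-formyl, 9α-OH)
Conditions: TEMPO (0.2 equiv), PhI(OAc)2 (1.2 equiv), CH2Cl2, rt
Reagents that add atoms: none
Why: Oxoammonium (TEMPO) oxidation is selective for the primary alcohol over the hindered secondary 9α-OH; the neopentyl aldehyde has no α-hydrogen to epimerise.

**Step 17**
Reactants: 22 aldehyde
Product: 23 C10 α-vinyl compound (C1=C2), 9α-OH
Conditions: Ph3PCH3Br, KN(SiMe3)2, THF, 0 °C; then 22, −78 to 0 °C
Reagents that add atoms: methyltriphenylphosphonium bromide, C[P+](c1ccccc1)(c1ccccc1)c1ccccc1.[Br-]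
Why: Wittig methylenation of a non-enolisable aldehyde; excess ylide tolerates the free 9-OH and the low temperature suppresses retro-aldol cleavage.

**Step 18**
Reactants: 23 vinyl alcohol
Product: 24 (1R)-1,2-epoxide (oxiranyl α on C10), 9α-OH
Conditions: VO(O-i-Pr)3 (5 mol %), N,N′-[(1R,2R)-cyclohexane-1,2-diyl]bis(N-hydroxy-2,2-diphenylacetamide) (6 mol %), cumene hydroperoxide, toluene, 0 °C to rt
Reagents that add atoms: cumene hydroperoxide, CC(C)(OO)c1ccccc1
Why: Hydroxyl-directed vanadium-catalysed epoxidation of a homoallylic alcohol; 9α-OH is the only free hydroxyl, so only the C1=C2 vinyl reacts, and the chiral bis-hydroxamic acid on pentavalent vanadium is relied on to deliver oxygen to the Si face of C1 (1R).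

**Step 19**
Reactants: 24 epoxide
Product: 25 tetraol: 8α-OH, 9α-OH, 12-OH, 15-OH, 6β-ester, (1R)-epoxide
Conditions: Bu4NF/AcOH (1:1), THF, 0 to 40 °C
Reagents that add atoms: none
Why: Buffered fluoride desilylation removes the three TBS groups without free alkoxide, so the ester does not migrate and the epoxide is not opened.

**Step 20**
Reactants: 25 tetraol
Product: 28 target CNP0593558.1, via 12,15-dialdehyde 26 (not isolated), via 8,12-lactol 27 (not isolated)
Conditions: activated MnO2 (excess), CH2Cl2, rt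
Reagents that add atoms: none
Why: Tandem allylic oxidation/oxidative lactonisation; MnO2 oxidises only the two allylic primary alcohols, the C15 aldehyde stays as the enal, and the C12 aldehyde is trapped by the equatorial 8α-OH as the trans-fused lactol, which is oxidised on to the α-methylene γ-lactone while the saturated 9α-OH is untouched.

**Compound list**
1 | 2-bromoprop-2-en-1-ol | OCC(Br)=C | starting material
2 | tert-butyl[(2-bromoprop-2-en-1-yl)oxy]dimethylsilane | C=C(Br)CO[Si](C)(C)C(C)(C)C | intermediate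
3 | tert-butyldimethyl{[2-(4,4,5,5-tetramethyl-1,3,2-dioxaborolan-2-yl)prop-2-en-1-yl]oxy}silane | C=C(CO[Si](C)(C)C(C)(C)C)B1OC(C)(C)C(C)(C)O1 | intermediate
4 | 4-methoxy-2-methylphenol | COc1ccc(O)c(C)c1 | starting material
5 | 4,4-dimethoxy-2-methylcyclohexa-2,5-dien-1-one | COC1(OC)C=CC(=O)C(C)=C1 | intermediate
6 | (5S)-5-[3-(tert-butyldimethylsilyloxy)prop-1-en-2-yl]-4,4-dimethoxy-2-methylcyclohex-2-en-1-one | C1[C@@H](C(=C)CO[Si](C)(C)C(C)(C)C)C(OC)(OC)C=C(C)C1=O | intermediate
7 | lithium dienolate of 6 (C8=C9–OLi), not isolated | [Li]OC1=C[C@@H](C(=C)CO[Si](C)(C)C(C)(C)C)C(OC)(OC)C=C1C | intermediate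
8 | C9 trimethylsilyl dienol ether of 6 | C[Si](C)(C)OC1=C[C@@H](C(=C)CO[Si](C)(C)C(C)(C)C)C(OC)(OC)C=C1C | intermediate
9 | 8α-trimethylsilyloxy ketone, not isolated | C[Si](C)(C)O[C@@H]1[C@@H](C(=C)CO[Si](C)(C)C(C)(C)C)C(OC)(OC)C=C(C)C1=O | intermediate
10 | (5R,6R)-5-[3-(tert-butyldimethylsilyloxy)prop-1-en-2-yl]-6-hydroxy-4,4-dimethoxy-2-methylcyclohex-2-en-1-one (8α-OH) | O[C@@H]1[C@@H](C(=C)CO[Si](C)(C)C(C)(C)C)C(OC)(OC)C=C(C)C1=O | intermediate
11 | (5R,6R)-6-(tert-butyldimethylsilyloxy)-5-[3-(tert-butyldimethylsilyloxy)prop-1-en-2-yl]-4,4-dimethoxy-2-methylcyclohex-2-en-1-one | CC(C)(C)[Si](C)(C)O[C@@H]1[C@@H](C(=C)CO[Si](C)(C)C(C)(C)C)C(OC)(OC)C=C(C)C1=O | intermediate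
12 | 9β-allylic alcohol (9β-OH trans to 8α-OTBS; 6,6-dimethoxy; 7β side chain) | CC(C)(C)[Si](C)(C)O[C@@H]1[C@@H](C(=C)CO[Si](C)(C)C(C)(C)C)C(OC)(OC)C=C(C)[C@H]1O | intermediate
13 | 9α-(4-nitrobenzoate) (9-O cis to 8α-OTBS), not isolated | CC(C)(C)[Si](C)(C)O[C@@H]1[C@@H](C(=C)CO[Si](C)(C)C(C)(C)C)C(OC)(OC)C=C(C)[C@@H]1OC(=O)c2ccc(cc2)[N+](=O)[O-] | intermediate
14 | 9α-allylic alcohol (cis-8α,9α-diol 8-O-TBS ether; 6,6-dimethoxy) | CC(C)(C)[Si](C)(C)O[C@@H]1[C@@H](C(=C)CO[Si](C)(C)C(C)(C)C)C(OC)(OC)C=C(C)[C@@H]1O | intermediate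
15 | γ-hydroxy enone (C6=O, C5=C10, 9α-OH, 8α-OTBS, 7β side chain) | CC(C)(C)[Si](C)(C)O[C@@H]1[C@@H](C(=C)CO[Si](C)(C)C(C)(C)C)C(=O)C=C(C)[C@@H]1O | intermediate
16 | 9α-O-[(bromomethyl)dimethylsilyl] ether of 15 | CC(C)(C)[Si](C)(C)O[C@@H]1[C@@H](C(=C)CO[Si](C)(C)C(C)(C)C)C(=O)C=C(C)[C@@H]1O[Si](C)(C)CBr | intermediate
17 | cis-fused oxasilolane ketone (6-oxo; 5β and 7β side chains; 8α-OTBS; 10β-methyl; C1H2 α bridged by SiMe2 to 9α-O) | CC(C)(C)[Si](C)(C)O[C@@H]1[C@@H](C(=C)CO[Si](C)(C)C(C)(C)C)C(=O)[C@@H](C(=C)CO[Si](C)(C)C(C)(C)C)[C@]2(C)C[Si](C)(C)O[C@H]12 | intermediate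
18 | 6β-alcohol of 17 | CC(C)(C)[Si](C)(C)O[C@@H]1[C@@H](C(=C)CO[Si](C)(C)C(C)(C)C)[C@@H](O)[C@@H](C(=C)CO[Si](C)(C)C(C)(C)C)[C@]2(C)C[Si](C)(C)O[C@H]12 | intermediate
19 | (S)-2-methylbutanoic anhydride | CC[C@H](C)C(=O)OC(=O)[C@@H](C)CC | starting material
20 | 6β-O-[(2S)-2-methylbutanoyl] ester of 18 | CC(C)(C)[Si](C)(C)O[C@@H]1[C@@H](C(=C)CO[Si](C)(C)C(C)(C)C)[C@@H](OC(=O)[C@@H](C)CC)[C@@H](C(=C)CO[Si](C)(C)C(C)(C)C)[C@]2(C)C[Si](C)(C)O[C@H]12 | intermediate
21 | diol (C10 α-CH2OH, 9α-OH) | CC(C)(C)[Si](C)(C)O[C@@H]1[C@@H](C(=C)CO[Si](C)(C)C(C)(C)C)[C@@H](OC(=O)[C@@H](C)CC)[C@@H](C(=C)CO[Si](C)(C)C(C)(C)C)[C@](C)(CO)[C@@H]1O | intermediate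
22 | C1 aldehyde (C10 α-CHO, 9α-OH) | CC(C)(C)[Si](C)(C)O[C@@H]1[C@@H](C(=C)CO[Si](C)(C)C(C)(C)C)[C@@H](OC(=O)[C@@H](C)CC)[C@@H](C(=C)CO[Si](C)(C)C(C)(C)C)[C@](C)(C=O)[C@@H]1O | intermediate
23 | C10 α-vinyl compound, 9α-OH | CC(C)(C)[Si](C)(C)O[C@@H]1[C@@H](C(=C)CO[Si](C)(C)C(C)(C)C)[C@@H](OC(=O)[C@@H](C)CC)[C@@H](C(=C)CO[Si](C)(C)C(C)(C)C)[C@](C)(C=C)[C@@H]1O | intermediate
24 | (1R)-1,2-epoxide, tris-TBS ether | CC(C)(C)[Si](C)(C)O[C@@H]1[C@@H](C(=C)CO[Si](C)(C)C(C)(C)C)[C@@H](OC(=O)[C@@H](C)CC)[C@@H](C(=C)CO[Si](C)(C)C(C)(C)C)[C@](C)([C@@H]2CO2)[C@@H]1O | intermediate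
25 | tetraol (8α-, 9α-, 12-, 15-OH; 6β-ester; 1R-epoxide) | O[C@@H]1[C@@H](C(=C)CO)[C@@H](OC(=O)[C@@H](C)CC)[C@@H](C(=C)CO)[C@](C)([C@@H]2CO2)[C@@H]1O | intermediate
26 | 12,15-dialdehyde, not isolated | O[C@@H]1[C@@H](C(=C)C=O)[C@@H](OC(=O)[C@@H](C)CC)[C@@H](C(=C)C=O)[C@](C)([C@@H]2CO2)[C@@H]1O | intermediate
27 | 8,12-lactol (anomer mixture), not isolated | C=C1C(O)O[C@@H]2[C@@H]1[C@@H](OC(=O)[C@@H](C)CC)[C@@H](C(=C)C=O)[C@](C)([C@@H]1CO1)[C@@H]2O | intermediate
28 | CNP0593558.1 | C=C1C(=O)O[C@@H]2[C@@H]1[C@@H](OC(=O)[C@@H](C)CC)[C@@H](C(=C)C=O)[C@](C)([C@@H]1CO1)[C@@H]2O | target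

**Step count**
Total: 20 steps. Longest linear sequence: 19 steps (steps 1, 2, 4–20); the arene branch is steps 3–20 (18 steps).

**Three steps most likely to fail**

Step 12 (the proposed new method). Risks: premature capture of the α-silyl radical by nickel before cyclisation, simple reduction of the C5 α-keto radical, or homocoupling of 2. Fallback with known chemistry, from 16 back to 17: slow addition of Bu3SnH/AIBN (benzene, 80 °C) effects the same 5-exo cyclisation, and the α-keto radical is simply reduced, giving the C5-unsubstituted cis-fused oxasilolane ketone F1. Kinetic deprotonation of the C5 methylene with LiN(SiMe3)2 (THF, −78 °C) and palladium-catalysed ketone α-alkenylation with bromide 2 (Pd2(dba)3, P(t-Bu)3, rt) then give 17, where the route is rejoined. The C5 (methylene) versus C7 (methine) regioselectivity of that enolisation is the weak point of this fallback.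

Step 18 (C1 configuration). A terminal vinyl group on a quaternary carbon is a slow substrate, and the facial sense rests on ligand control that may be mismatched with the substrate; the ligand enantiomer named is an assignment to be confirmed on a model. Fallback, from aldehyde 22 (skipping 23) back to 24: Corey–Chaykovsky methylenation with dimethylsulfonium methylide (Me3SI, KN(SiMe3)2, THF, −20 °C) gives 24 together with its C1 epimer, the (1S)-epoxide F2. Jacobsen hydrolytic kinetic resolution with (R,R)-(salen)Co(OAc) (trivalent cobalt) and 0.6 equiv of water hydrolyses F2 to the (1S)-1,2-diol F3, which is separated, leaving 24.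

Step 9 (Mitsunobu inversion). The hindered allylic carbinol next to a silyloxy methine may eliminate to a diene or react SN2′. Fallback, from 11 directly to 14 (skipping 12 and 13): reagent-controlled 1,2-reduction with (S)-2-methyl-CBS-oxazaborolidine and catecholborane (toluene, −78 °C), with the trisubstituted alkenyl side acting as the large group, sets 9α-OH in one step. This fallback makes no new compound (F0).

**Further compounds**
F1 | step 12 | C5-unsubstituted cis-fused oxasilolane ketone (6-oxo, C5H2, 7β side chain, 8α-OTBS, 10β-methyl, C1H2–SiMe2–O9) | CC(C)(C)[Si](C)(C)O[C@@H]1[C@@H](C(=C)CO[Si](C)(C)C(C)(C)C)C(=O)C[C@]2(C)C[Si](C)(C)O[C@H]12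
F2 | step 18 | (1S)-epoxide, C1 epimer of 24 | CC(C)(C)[Si](C)(C)O[C@@H]1[C@@H](C(=C)CO[Si](C)(C)C(C)(C)C)[C@@H](OC(=O)[C@@H](C)CC)[C@@H](C(=C)CO[Si](C)(C)C(C)(C)C)[C@](C)([C@H]2CO2)[C@@H]1O
F3 | step 18 | (1S)-1,2-diol from hydrolysis of F2 | CC(C)(C)[Si](C)(C)O[C@@H]1[C@@H](C(=C)CO[Si](C)(C)C(C)(C)C)[C@@H](OC(=O)[C@@H](C)CC)[C@@H](C(=C)CO[Si](C)(C)C(C)(C)C)[C@](C)([C@H](O)CO)[C@@H]1O
F0 | step 9 | none | none
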